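The route rests on cutting the C3–C4 bond of the δ-lactone (ring B) of the 4-arylchroman-2-one. C4 is the one sp3 carbon flanked by two arenes. It lies para to O7 of ring A and para to the oxygen of ring D, so its C–H bond is hydridic. In one operation DDQ converts C4–H into a diarylcarbenium ion (an O-benzylated p-quinone methide). A malonate carbon C3, tied to ring A through O1 and held on a chiral copper bis(oxazoline) complex, then closes ring B and sets C4. The precursor is an open aryl benzyl malonate of a diarylmethane that already carries the methoxypyranone (ring C). The extra ester leaves as CO2 at the end.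

Key step: step 9

Numbering: chroman-2-one numbering (O1, C2, C3, C4, C4a, C5 to C8, C8a). Ring A is the benzo ring, ring B the lactone, ring C the 4-methoxy-2-pyranone on C6, and ring D the 4-hydroxyphenyl group on C4. The target is the (4R) enantiomer.

The ligand antipode in step 9 is the one that delivers (4R). The sense of induction for a tethered electrophile cannot be predicted with certainty, so the first experiment settles the choice between the two equally available enantiomers.

Step 1
Reactants: 1 2,4-dihydroxy-6-methylbenzaldehyde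
Product: 2 3-bromo-4,6-dihydroxy-2-methylbenzaldehyde
Conditions: NBS (1.0 equiv), MeCN, 0 °C
Reagents that add atoms: N-bromosuccinimide, O=C1CCC(=O)N1Br
Why: Electrophilic aromatic bromination: C5 of 1 is ortho to the free 4-OH and para to the chelated 2-OH and is the site at which this aldehyde is known to be halogenated (SO2Cl2 chlorination), whereas C3 lies between two oxygens, and one equivalent of NBS in the cold limits dibromination.

Step 2
Reactants: 2 3-bromo-4,6-dihydroxy-2-methylbenzaldehyde
Product: 3 3-bromo-6-hydroxy-4-(methoxymethoxy)-2-methylbenzaldehyde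
Conditions: MOMCl (1.05 equiv), K2CO3, acetone, 0 °C to rt
Reagents that add atoms: chloromethyl methyl ether, COCCl
Why: Williamson-type O-alkylation: only the 4-OH, para to the formyl group and ortho to bromine, is acidic and free enough to react, because the 6-OH is locked in a hydrogen bond to the aldehyde oxygen.

Step 3
Reactants: 3 3-bromo-6-hydroxy-4-(methoxymethoxy)-2-methylbenzaldehyde
Product: 4 6-(benzyloxy)-3-bromo-4-(methoxymethoxy)-2-methylbenzaldehyde
Conditions: BnBr, K2CO3, DMF, 50 °C
Reagents that add atoms: benzyl bromide, BrCc1ccccc1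
Why: Williamson ether synthesis: in warm DMF the remaining chelated phenol is alkylated, and the aldehyde, the bromide and the MOM acetal are inert to K2CO3.

Step 4
Reactants: 4 6-(benzyloxy)-3-bromo-4-(methoxymethoxy)-2-methylbenzaldehyde; 5 methyl (E)-3-methoxybut-2-enoate
Product: 7 (±)-6-[6-(benzyloxy)-3-bromo-4-(methoxymethoxy)-2-methylphenyl]-4-methoxy-5,6-dihydro-2H-pyran-2-one, via lithium dienolate 6 (not isolated)
Conditions: LDA, 5, THF, −78 °C; then 4, −78 °C to rt; sat. NH4Cl
Reagents that add atoms: none
Why: Vinylogous aldol addition followed by lactonisation: attack through the γ-carbon gives an alkoxide that closes irreversibly onto the ester, which is cis to the γ-carbon in the (E)-ester, while the α-adduct can revert, and the new stereocentre C6 of the dihydropyranone is formed racemic and is erased in step 5.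

Step 5
Reactants: 7 (±)-6-[6-(benzyloxy)-3-bromo-4-(methoxymethoxy)-2-methylphenyl]-4-methoxy-5,6-dihydro-2H-pyran-2-one
Product: 8 6-[6-(benzyloxy)-3-bromo-4-(methoxymethoxy)-2-methylphenyl]-4-methoxy-2H-pyran-2-one
Conditions: DDQ, 1,4-dioxane, 100 °C
Reagents that add atoms: none
Why: DDQ dehydrogenation: hydride leaves from the C6–H bond of the dihydropyranone, which is benzylic to an arene with ortho and para alkoxy groups and next to the ring oxygen, and loss of H5 then gives the conjugated 2-pyranone, while the aryl methyl group (meta to both oxygens) and the plain benzyl ether are much less hydridic.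

Step 6
Reactants: 8 6-[6-(benzyloxy)-3-bromo-4-(methoxymethoxy)-2-methylphenyl]-4-methoxy-2H-pyran-2-one; 9 4-(benzyloxy)benzyl chloride
Product: 11 6-{6-(benzyloxy)-3-[4-(benzyloxy)benzyl]-4-(methoxymethoxy)-2-methylphenyl}-4-methoxy-2H-pyran-2-one, via benzylzinc chloride 10 (not isolated)
Conditions: 9, Zn dust, LiCl, THF, 25 °C; then 8, Pd(OAc)2 (cat.), SPhos (cat.), THF, 50 °C
Reagents that add atoms: none
Why: Negishi coupling: the benzylzinc chloride made by LiCl-assisted zinc insertion has no β-hydrogen and does not attack the pyranone, and the bulky electron-rich SPhos ligand lets zerovalent palladium insert into the doubly ortho-substituted C–Br bond.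

Step 7
Reactants: 11 6-{6-(benzyloxy)-3-[4-(benzyloxy)benzyl]-4-(methoxymethoxy)-2-methylphenyl}-4-methoxy-2H-pyran-2-one
Product: 12 6-{6-(benzyloxy)-3-[4-(benzyloxy)benzyl]-4-hydroxy-2-methylphenyl}-4-methoxy-2H-pyran-2-one
Conditions: conc. HCl (cat.), MeOH–THF, 45 °C
Reagents that add atoms: none
Why: Acid-catalysed acetal exchange: the MOM group is transferred to methanol, whereas the benzyl ethers and the vinylogous ester OMe of ring C are stable to dilute acid.

Step 8
Reactants: 12 6-{6-(benzyloxy)-3-[4-(benzyloxy)benzyl]-4-hydroxy-2-methylphenyl}-4-methoxy-2H-pyran-2-one; 13 3-(benzyloxy)-3-oxopropanoic acid (mono-benzyl malonate)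
Product: 14 benzyl 5-(benzyloxy)-2-[4-(benzyloxy)benzyl]-4-(4-methoxy-2-oxo-2H-pyran-6-yl)-3-methylphenyl malonate
Conditions: DCC, DMAP (cat.), CH2Cl2, 0 °C to rt
Reagents that add atoms: none
Why: Steglich esterification: the only free hydroxyl group is the later O1, and DCC with catalytic DMAP couples it to the malonic half ester under neutral conditions that leave the pyranone untouched.

Step 9
Reactants: 14 benzyl 5-(benzyloxy)-2-[4-(benzyloxy)benzyl]-4-(4-methoxy-2-oxo-2H-pyran-6-yl)-3-methylphenyl malonate
Product: 16 benzyl (3R,4R)-7-(benzyloxy)-4-[4-(benzyloxy)phenyl]-6-(4-methoxy-2-oxo-2H-pyran-6-yl)-5-methyl-2-oxo-3,4-dihydro-2H-chromene-3-carboxylate, via diarylcarbenium ion 15 (not isolated)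
Conditions: Cu(OTf)2 (20 mol %), 2,2'-(propane-2,2-diyl)bis(4-tert-butyl-4,5-dihydro-1,3-oxazole) (22 mol %, antipode giving the (4R) product), 4 Å MS, CH2Cl2, 0 °C; DDQ (1.0 equiv) added slowly, 0 °C to rt
Reagents that add atoms: none
Why: Proposed new method: DDQ abstracts hydride from the C4–H2 group of 14, the only C–H flanked by two arenes that each carry a para oxygen (O7 on ring A, the oxygen of ring D), to give carbenium ion 15 (an O-benzylated p-quinone methide), while the reduced DDQ anion deprotonates the malonate that is chelated through both carbonyl oxygens to the divalent copper bis(oxazoline) complex. The copper enolate carbon C3, held to ring A through O1, then attacks C4 and closes ring B in a 6-(enolendo)-exo-trig mode; the closest known reaction types are the DDQ-mediated enantioselective cross-dehydrogenative coupling of 3-arylmethylindoles with malonates bound to a chiral copper bis(oxazoline) Lewis acid, the DDQ-induced oxidative C–H cleavage and cyclisation with tethered enol nucleophiles, and the intramolecular 1,6-addition of aryl ester enolates to p-quinone methides that gives 4-aryl hydrocoumarins. C4 is set by the ligand: the tert-butyl group next to the aryl ester blocks one face of the planar chelate, and the short O1 tether together with the 5-methyl group lets C4 reach the open face only with ring D turned away from the chelate (pseudoaxial), so that the face choice at C3 is translated into (4R). C3 is formed trans to ring D, is epimerisable and is erased in step 10. The step needs chemoselective oxidation (the OCH2Ph groups lack a second aryl donor and the 5-methyl group is meta to both ring A oxygens) and no second dehydrogenation to the coumarin, which the slow addition of one equivalent of DDQ and the electron-poor malonyl carbon next to C4–H in 16 should secure.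

Step 10
Reactants: 16 benzyl (3R,4R)-7-(benzyloxy)-4-[4-(benzyloxy)phenyl]-6-(4-methoxy-2-oxo-2H-pyran-6-yl)-5-methyl-2-oxo-3,4-dihydro-2H-chromene-3-carboxylate
Product: 18 (4R)-7-hydroxy-4-(4-hydroxyphenyl)-6-(4-methoxy-2-oxo-2H-pyran-6-yl)-5-methyl-3,4-dihydro-2H-chromen-2-one, via carboxylic acid 17 (not isolated)
Conditions: H2 (1 atm), Pd/C, EtOAc–THF, rt; filter; then toluene–AcOH, 90 °C
Reagents that add atoms: none
Why: Hydrogenolysis of the two aryl benzyl ethers and the benzyl ester followed by thermal decarboxylation of the β-carbonyl acid through a cyclic transition state: C3 becomes CH2, C4 is not involved, 4-methoxy-2-pyranones survive Pd/C at one atmosphere, and the weakly acidic medium keeps both para phenols protonated so that retro-1,6-addition should not scramble C4.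

Compound list
1 | 2,4-dihydroxy-6-methylbenzaldehyde | Cc1cc(O)cc(O)c1C=O | starting material
2 | 3-bromo-4,6-dihydroxy-2-methylbenzaldehyde | Cc1c(Br)c(O)cc(O)c1C=O | intermediate
3 | 3-bromo-6-hydroxy-4-(methoxymethoxy)-2-methylbenzaldehyde | Cc1c(Br)c(OCOC)cc(O)c1C=O | intermediate
4 | 6-(benzyloxy)-3-bromo-4-(methoxymethoxy)-2-methylbenzaldehyde | Cc1c(Br)c(OCOC)cc(OCc2ccccc2)c1C=O | intermediate
5 | methyl (E)-3-methoxybut-2-enoate | C/C(OC)=C\C(=O)OC | starting material
6 | lithium dienolate of 5 (O-lithio 1,3-dimethoxybuta-1,3-dien-1-olate) | C=C(OC)C=C(OC)O[Li] | intermediate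
7 | (±)-6-[6-(benzyloxy)-3-bromo-4-(methoxymethoxy)-2-methylphenyl]-4-methoxy-5,6-dihydro-2H-pyran-2-one | COC1=CC(=O)OC(C1)c1c(C)c(Br)c(OCOC)cc1OCc1ccccc1 | intermediate
8 | 6-[6-(benzyloxy)-3-bromo-4-(methoxymethoxy)-2-methylphenyl]-4-methoxy-2H-pyran-2-one | COc1cc(-c2c(C)c(Br)c(OCOC)cc2OCc2ccccc2)oc(=O)c1 | intermediate
9 | 4-(benzyloxy)benzyl chloride | ClCc1ccc(OCc2ccccc2)cc1 | starting material
10 | [4-(benzyloxy)benzyl]zinc chloride | Cl[Zn]Cc1ccc(OCc2ccccc2)cc1 | intermediate
11 | 6-{6-(benzyloxy)-3-[4-(benzyloxy)benzyl]-4-(methoxymethoxy)-2-methylphenyl}-4-methoxy-2H-pyran-2-one | COc1cc(-c2c(C)c(Cc3ccc(OCc4ccccc4)cc3)c(OCOC)cc2OCc2ccccc2)oc(=O)c1 | intermediate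
12 | 6-{6-(benzyloxy)-3-[4-(benzyloxy)benzyl]-4-hydroxy-2-methylphenyl}-4-methoxy-2H-pyran-2-one | COc1cc(-c2c(C)c(Cc3ccc(OCc4ccccc4)cc3)c(O)cc2OCc2ccccc2)oc(=O)c1 | intermediate
13 | 3-(benzyloxy)-3-oxopropanoic acid (mono-benzyl malonate) | O=C(O)CC(=O)OCc1ccccc1 | starting material
14 | benzyl 5-(benzyloxy)-2-[4-(benzyloxy)benzyl]-4-(4-methoxy-2-oxo-2H-pyran-6-yl)-3-methylphenyl malonate | COc1cc(-c2c(C)c(Cc3ccc(OCc4ccccc4)cc3)c(OC(=O)CC(=O)OCc3ccccc3)cc2OCc2ccccc2)oc(=O)c1 | intermediate
15 | diarylcarbenium ion from 14 (O-benzylated p-quinone methide, cation at the later C4) | COc1cc(-c2c(C)c([CH+]c3ccc(OCc4ccccc4)cc3)c(OC(=O)CC(=O)OCc3ccccc3)cc2OCc2ccccc2)oc(=O)c1 | intermediate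
16 | benzyl (3R,4R)-7-(benzyloxy)-4-[4-(benzyloxy)phenyl]-6-(4-methoxy-2-oxo-2H-pyran-6-yl)-5-methyl-2-oxo-3,4-dihydro-2H-chromene-3-carboxylate (3,4-trans) | COc1cc(-c2c(OCc3ccccc3)cc3c(c2C)[C@@H](c2ccc(OCc4ccccc4)cc2)[C@H](C(=O)OCc2ccccc2)C(=O)O3)oc(=O)c1 | intermediate
17 | (3R,4R)-7-hydroxy-4-(4-hydroxyphenyl)-6-(4-methoxy-2-oxo-2H-pyran-6-yl)-5-methyl-2-oxo-3,4-dihydro-2H-chromene-3-carboxylic acid | COc1cc(-c2c(O)cc3c(c2C)[C@@H](c2ccc(O)cc2)[C@H](C(=O)O)C(=O)O3)oc(=O)c1 | intermediate
18 | (4R)-7-hydroxy-4-(4-hydroxyphenyl)-6-(4-methoxy-2-oxo-2H-pyran-6-yl)-5-methyl-3,4-dihydro-2H-chromen-2-one | COc1cc(-c2c(O)cc3c(c2C)[C@@H](c2ccc(O)cc2)CC(=O)O3)oc(=O)c1 | target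

Total step count: 10. Longest linear sequence: 10 steps (1 to 18). Compounds 5, 9 and 13 are bought.

Steps most likely to fail

Step 9 (the step with the label). Three things may go wrong.
- Hydride abstraction may be slow on the twisted ring A system.
- It may instead outrun the copper cycle, so that the cation is taken up by uncomplexed malonate or by the neighbouring ester carbonyl, with loss of facial control.
- A second dehydrogenation may lead on to the coumarin.

The fallback uses known chemistry, sets out from 12 and comes back at 18. DDQ in wet dioxane oxidises the diarylmethane 12 to the o-hydroxybenzophenone F1. (Triphenylphosphoranylidene)ketene in hot toluene acylates the phenol, and the acyl ylide closes C3–C4 as a double bond by intramolecular Wittig olefination to the 4-arylcoumarin F2. Copper hydride asymmetric 1,4-reduction follows (CuCl, NaOtBu, the DTBM-SEGPHOS antipode that gives 4R, pinacolborane). This reaction type is established for 4-arylcoumarins and gives the dibenzyl ether F3. Hydrogenolysis (H2, Pd/C) then gives 18.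

Step 5. Hydride abstraction from the hindered C6–H of the dihydropyranone may be slow, and long heating with DDQ may cost the MOM or benzyl groups. The fallback sets out from 4, comes back at 8, and brings the side chain to the ketone level before the ring is closed. The lithium dienolate of 2,2,6-trimethyl-4H-1,3-dioxin-4-one adds to 4 to give the secondary alcohol F4. Dess–Martin periodinane gives the ketone F5. Thermolysis in toluene at 110 °C (loss of acetone, acylketene, closure by the enol oxygen) gives the 4-hydroxy-2-pyranone F6. Me2SO4 and K2CO3 in acetone give 8.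

Step 10. Ring C may be partly saturated on palladium. Heating the malonyl-type acid with both para phenols free may also allow reversible opening of the C3–C4 bond (retro-1,6-addition), with erosion of the C4 configuration. The fallback sets out from 16, comes back at 18, is reordered, and is non-reductive at its end. Pd(OAc)2, Et3SiH and Et3N cleave only the benzyl ester and give the dibenzyl ether acid F7 with both phenols still masked. F7 loses CO2 in warm toluene to give the dibenzyl ether F3 described above. BCl3 and pentamethylbenzene in CH2Cl2 at −78 °C then remove the two aryl benzyl ethers and give 18.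

Further compounds
F1 | step 9 | [4-(benzyloxy)-6-hydroxy-3-(4-methoxy-2-oxo-2H-pyran-6-yl)-2-methylphenyl][4-(benzyloxy)phenyl]methanone | COc1cc(-c2c(C)c(C(=O)c3ccc(OCc4ccccc4)cc3)c(O)cc2OCc2ccccc2)oc(=O)c1
F2 | step 9 | 7-(benzyloxy)-4-[4-(benzyloxy)phenyl]-6-(4-methoxy-2-oxo-2H-pyran-6-yl)-5-methyl-2H-chromen-2-one | COc1cc(-c2c(OCc3ccccc3)cc3oc(=O)cc(-c4ccc(OCc5ccccc5)cc4)c3c2C)oc(=O)c1
F3 | step 9 | (4R)-7-(benzyloxy)-4-[4-(benzyloxy)phenyl]-6-(4-methoxy-2-oxo-2H-pyran-6-yl)-5-methyl-3,4-dihydro-2H-chromen-2-one | COc1cc(-c2c(OCc3ccccc3)cc3c(c2C)[C@@H](c2ccc(OCc4ccccc4)cc2)CC(=O)O3)oc(=O)c1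
F4 | step 5 | (±)-6-{2-[6-(benzyloxy)-3-bromo-4-(methoxymethoxy)-2-methylphenyl]-2-hydroxyethyl}-2,2-dimethyl-4H-1,3-dioxin-4-one | CC1(C)OC(=O)C=C(CC(O)c2c(C)c(Br)c(OCOC)cc2OCc2ccccc2)O1
F5 | step 5 | 6-{2-[6-(benzyloxy)-3-bromo-4-(methoxymethoxy)-2-methylphenyl]-2-oxoethyl}-2,2-dimethyl-4H-1,3-dioxin-4-one | CC1(C)OC(=O)C=C(CC(=O)c2c(C)c(Br)c(OCOC)cc2OCc2ccccc2)O1
F6 | step 5 | 6-[6-(benzyloxy)-3-bromo-4-(methoxymethoxy)-2-methylphenyl]-4-hydroxy-2H-pyran-2-one | Oc1cc(-c2c(C)c(Br)c(OCOC)cc2OCc2ccccc2)oc(=O)c1
F7 | step 10 | (3R,4R)-7-(benzyloxy)-4-[4-(benzyloxy)phenyl]-6-(4-methoxy-2-oxo-2H-pyran-6-yl)-5-methyl-2-oxo-3,4-dihydro-2H-chromene-3-carboxylic acid | COc1cc(-c2c(OCc3ccccc3)cc3c(c2C)[C@@H](c2ccc(OCc4ccccc4)cc2)[C@H](C(=O)O)C(=O)O3)oc(=O)c1
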